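**Retrosynthetic overview**

1. The target, (2R,3S)-trans-dihydrobenzofuran with a (1R) side-chain carbinol, is traced back to bis-tigloylation of an enal diol, α-methylenation of a C2 acetaldehyde, and selective oxidation of the primary alcohol of a trans triol.
2. Key disconnection C3–C3a: a light-driven chromium/nickel-catalysed closure of an o-iodoaryl ether onto a lactol (masked α-aryloxy aldehyde), which sets C3 trans to the C2 chain.
3. Disconnection O1–C2: SN2 inversion of the triflate of (S)-α-hydroxy-γ-butyrolactone by an o-iodophenoxide, followed by lactone-to-lactol reduction.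
4. The iodophenol comes from ortho-iodination of (R)-4-(1-hydroxyethyl)phenol, whose carbinol centre is carried through unchanged.
5. Ring order: the benzene ring and the butyrolactone are bought; the only ring built is the dihydrofuran ring (step 4), and the lactol ring is opened in that same step.

Assumption: the two enantiopure starting materials (≥98% ee) and tiglic anhydride are taken as catalogue items.

**Route**

Step 1
Reactants: 1 (R)-4-(1-hydroxyethyl)phenol
Product: 2 4-[(1R)-1-hydroxyethyl]-2-iodophenol
Conditions: NIS (1.0 equiv), MeCN, 0 °C to rt, dark, no acid additive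
Reagents that add atoms: N-iodosuccinimide, O=C1CCC(=O)N1I
Why: Electrophilic aromatic iodination of a para-blocked phenol can only occur at the two equivalent ortho positions, and the acid-free conditions leave the ionisable p-hydroxybenzylic carbinol centre untouched.

Step 2
Reactants: 2 4-[(1R)-1-hydroxyethyl]-2-iodophenol; 3 (S)-3-hydroxydihydrofuran-2(3H)-one
Product: 5 (3R)-3-{4-[(1R)-1-hydroxyethyl]-2-iodophenoxy}dihydrofuran-2(3H)-one, via lactone triflate 4 (not isolated)
Conditions: 3, Tf2O (1.05 equiv), 2,6-lutidine (1.1 equiv), CH2Cl2, −78 to −20 °C; then 2 (0.9 equiv), K2CO3 (3 equiv), MeCN, −20 to 0 °C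
Reagents that add atoms: none
Why: Williamson-type SN2 etherification of an α-carbonyl triflate proceeds with clean inversion, turning the bought (S) carbinol into the (R) aryl ether that becomes C2, while K2CO3 deprotonates only the phenol so the benzylic alcohol does not compete.

Step 3
Reactants: 5 (3R)-3-{4-[(1R)-1-hydroxyethyl]-2-iodophenoxy}dihydrofuran-2(3H)-one
Product: 6 (3R)-3-{4-[(1R)-1-hydroxyethyl]-2-iodophenoxy}tetrahydrofuran-2-ol (anomer mixture)
Conditions: i-Bu2AlH (2.2 equiv), CH2Cl2, −78 °C; aq. potassium sodium tartrate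
Reagents that add atoms: none
Why: Partial reduction of a γ-lactone by DIBAL-H stops at the stable aluminium hemiacetal at −78 °C (the first equivalent is consumed by the free hydroxyl), giving a lactol that keeps the epimerisable α-aryloxy aldehyde masked; no existing stereocentre is touched.

Step 4
Reactants: 6 (3R)-3-{4-[(1R)-1-hydroxyethyl]-2-iodophenoxy}tetrahydrofuran-2-ol
Product: 8 (2R,3S)-2-(2-hydroxyethyl)-5-[(1R)-1-hydroxyethyl]-2,3-dihydro-1-benzofuran-3-ol, via hydroxy aldehyde 7 (not isolated)
Conditions: 4CzIPN (2 mol%), CrCl3·3THF (10 mol%), NiCl2·dme (2 mol%), 4,4′-di-tert-butyl-2,2′-bipyridine (12 mol%), Hantzsch ester (1.5 equiv), NaHCO3 (2 equiv), degassed DMF/THF 1:1, 450 nm LEDs, 25 °C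
Reagents that add atoms: none
Why: Proposed new method: a visible-light-driven, chromium/nickel co-catalysed intramolecular Nozaki–Hiyama–Kishi-type arylation of a lactol, in which excited 4CzIPN is reductively quenched by Hantzsch ester, its radical anion returns trivalent chromium to divalent chromium, divalent chromium reduces divalent nickel to zerovalent nickel, oxidative addition into the C–I bond and aryl transfer give an arylchromium that adds to the small equilibrium amount of open aldehyde 7 to form the C3–C3a bond and close the dihydrofuran ring, and the chromium alkoxide is released by the Hantzsch pyridinium proton; the bulky chromium-bound oxygen should sit anti to the C2 hydroxyethyl chain in the compact four-centre transition state, so the bought C2 centre sets C3 as the trans (3S) carbinol; the closest known reaction types are the stoichiometric intramolecular Nozaki–Hiyama–Kishi aryl iodide–aldehyde cyclisation and the light-driven chromium-catalysed allylation of aldehydes.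

Step 5
Reactants: 8 (2R,3S)-2-(2-hydroxyethyl)-5-[(1R)-1-hydroxyethyl]-2,3-dihydro-1-benzofuran-3-ol
Product: 9 2-{(2R,3S)-3-hydroxy-5-[(1R)-1-hydroxyethyl]-2,3-dihydro-1-benzofuran-2-yl}acetaldehyde
Conditions: [Cu(MeCN)4]OTf (5 mol%), 2,2′-bipyridine (5 mol%), TEMPO (5 mol%), N-methylimidazole (10 mol%), MeCN, air, rt
Reagents that add atoms: none
Why: Copper/TEMPO aerobic alcohol oxidation is sterically selective for primary over secondary (including benzylic) alcohols, and the trans ring fusion prevents the γ-hydroxy aldehyde from lactolising and over-oxidising, whereas any cis isomer from step 4 would lactolise and be separated here.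

Step 6
Reactants: 9 2-{(2R,3S)-3-hydroxy-5-[(1R)-1-hydroxyethyl]-2,3-dihydro-1-benzofuran-2-yl}acetaldehyde
Product: 11 2-{(2R,3S)-3-hydroxy-5-[(1R)-1-hydroxyethyl]-2,3-dihydro-1-benzofuran-2-yl}prop-2-enal, via Mannich base 10 (not isolated)
Conditions: 37% aq. CH2O (1.5 equiv), pyrrolidine (10 mol%), propionic acid (10 mol%), i-PrOH, 45 °C
Reagents that add atoms: formaldehyde, C=O
Why: Amine-catalysed Mannich condensation–elimination (organocatalytic α-methylenation of aldehydes) acts on the single enolisable CH2 under buffered conditions and creates no stereocentre; a reversible retro-oxa-Michael opening at C2 would re-close to the more stable trans isomer because C3 is fixed.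

Step 7
Reactants: 11 2-{(2R,3S)-3-hydroxy-5-[(1R)-1-hydroxyethyl]-2,3-dihydro-1-benzofuran-2-yl}prop-2-enal
Product: 13 (1R)-1-[(2R,3S)-3-{[(2E)-2-methylbut-2-enoyl]oxy}-2-(3-oxoprop-1-en-2-yl)-2,3-dihydro-1-benzofuran-5-yl]ethyl (2E)-2-methylbut-2-enoate (target CNP0292799.1), via side-chain monotiglate 12 (not isolated)
Conditions: tiglic anhydride (3 equiv), Et3N (4 equiv), DMAP (0.2 equiv), CH2Cl2, 0 °C to rt
Reagents that add atoms: tiglic anhydride, C/C=C(\C)C(=O)OC(=O)/C(C)=C/C
Why: DMAP-catalysed O-acylation with the anhydride esterifies both secondary carbinols with retention and keeps the stable (E) tiglate geometry, and in the trans isomer the C2–H is syn to the C3 ester so base-induced anti elimination to the benzofuran is disfavoured.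

**Compound list**

1 | (R)-4-(1-hydroxyethyl)phenol | C[C@@H](O)c1ccc(O)cc1 | starting material
2 | 4-[(1R)-1-hydroxyethyl]-2-iodophenol | C[C@@H](O)c1ccc(O)c(I)c1 | intermediate
3 | (S)-3-hydroxydihydrofuran-2(3H)-one ((S)-α-hydroxy-γ-butyrolactone) | O=C1OCC[C@@H]1O | starting material
4 | (S)-2-oxotetrahydrofuran-3-yl trifluoromethanesulfonate | O=C1OCC[C@@H]1OS(=O)(=O)C(F)(F)F | intermediate
5 | (3R)-3-{4-[(1R)-1-hydroxyethyl]-2-iodophenoxy}dihydrofuran-2(3H)-one | O=C1OCC[C@H]1Oc1ccc(cc1I)[C@@H](C)O | intermediate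
6 | (3R)-3-{4-[(1R)-1-hydroxyethyl]-2-iodophenoxy}tetrahydrofuran-2-ol (anomer mixture) | OC1OCC[C@H]1Oc1ccc(cc1I)[C@@H](C)O | intermediate
7 | (2R)-4-hydroxy-2-{4-[(1R)-1-hydroxyethyl]-2-iodophenoxy}butanal | OCC[C@H](C=O)Oc1ccc(cc1I)[C@@H](C)O | intermediate
8 | (2R,3S)-2-(2-hydroxyethyl)-5-[(1R)-1-hydroxyethyl]-2,3-dihydro-1-benzofuran-3-ol | OCC[C@H]1Oc2ccc([C@@H](C)O)cc2[C@@H]1O | intermediate
9 | 2-{(2R,3S)-3-hydroxy-5-[(1R)-1-hydroxyethyl]-2,3-dihydro-1-benzofuran-2-yl}acetaldehyde | O=CC[C@H]1Oc2ccc([C@@H](C)O)cc2[C@@H]1O | intermediate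
10 | 2-{(2R,3S)-3-hydroxy-5-[(1R)-1-hydroxyethyl]-2,3-dihydro-1-benzofuran-2-yl}-3-(pyrrolidin-1-yl)propanal | O=CC(CN1CCCC1)[C@H]1Oc2ccc([C@@H](C)O)cc2[C@@H]1O | intermediate
11 | 2-{(2R,3S)-3-hydroxy-5-[(1R)-1-hydroxyethyl]-2,3-dihydro-1-benzofuran-2-yl}prop-2-enal | C=C(C=O)[C@H]1Oc2ccc([C@@H](C)O)cc2[C@@H]1O | intermediate
12 | (1R)-1-[(2R,3S)-3-hydroxy-2-(3-oxoprop-1-en-2-yl)-2,3-dihydro-1-benzofuran-5-yl]ethyl (2E)-2-methylbut-2-enoate | C=C(C=O)[C@H]1Oc2ccc([C@@H](C)OC(=O)/C(C)=C/C)cc2[C@@H]1O | intermediate
13 | (1R)-1-[(2R,3S)-3-{[(2E)-2-methylbut-2-enoyl]oxy}-2-(3-oxoprop-1-en-2-yl)-2,3-dihydro-1-benzofuran-5-yl]ethyl (2E)-2-methylbut-2-enoate | C=C(C=O)[C@H]1Oc2ccc([C@@H](C)OC(=O)/C(C)=C/C)cc2[C@@H]1OC(=O)/C(C)=C/C | target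

**Step count and risks**

Total step count: 7. Longest linear sequence: 7 steps (1 to 13); 3 enters in step 2.

Steps most likely to fail:

Step 4 (the proposed new ring closure). The risks are slow opening of lactol 6, protodeiodination and an insufficient trans:cis ratio. The fallback uses known chemistry: it gives up the light-driven catalytic manifold and sets out from 6 with a classical stoichiometric Nozaki–Hiyama–Kishi cyclisation in the dark (CrCl2 6 equiv, NiCl2 2 mol%, DMF/THF, 25 °C, with divalent chromium as the stoichiometric reductant). This delivers triol 8 directly, where the route is rejoined; no new isolable compound arises (entry F0).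

Step 6. The β-aryloxy aldehyde 9 can open by retro-oxa-Michael reaction, or its free hydroxyls can add to the product enal. The fallback sets out from 9 and acylates both carbinols first (tiglic anhydride, DMAP, pyridine, CH2Cl2, 0 °C) to give the bis-tiglate aldehyde F4. This is then methylenated with the preformed iminium salt N,N-dimethylmethyleneiminium iodide and Et3N in CH2Cl2, passing through the dimethylaminomethyl Mannich base F5, which loses dimethylamine to give 13, where the route is rejoined at its end.

Step 2. The risks are elimination of triflate 4 to the butenolide, partial epimerisation, or sluggish attack of the hindered o-iodophenoxide. The fallback sets out from 2 and silylates both hydroxyls (TBSCl, imidazole, DMF) to the bis-silyl ether F1. The aryl silyl ether is cleaved selectively (K2CO3, MeOH, 0 °C) to the silyl-protected iodophenol F2. F2 is coupled with 3 under Mitsunobu conditions (PPh3, DIAD, THF, 0 °C; inversion at the lactone carbinol, and the protected benzylic oxygen cannot be activated) to the protected aryloxy lactone F3. Desilylation (TBAF, AcOH, THF) rejoins the route at 5.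

**Further compounds**

F1 | step 2 | tert-butyl{4-[(1R)-1-{[tert-butyl(dimethyl)silyl]oxy}ethyl]-2-iodophenoxy}dimethylsilane | C[C@@H](O[Si](C)(C)C(C)(C)C)c1ccc(O[Si](C)(C)C(C)(C)C)c(I)c1
F2 | step 2 | 4-[(1R)-1-{[tert-butyl(dimethyl)silyl]oxy}ethyl]-2-iodophenol | C[C@@H](O[Si](C)(C)C(C)(C)C)c1ccc(O)c(I)c1
F3 | step 2 | (3R)-3-{4-[(1R)-1-{[tert-butyl(dimethyl)silyl]oxy}ethyl]-2-iodophenoxy}dihydrofuran-2(3H)-one | O=C1OCC[C@H]1Oc1ccc(cc1I)[C@@H](C)O[Si](C)(C)C(C)(C)C
F0 | step 4 | none | none
F4 | step 6 | (1R)-1-[(2R,3S)-3-{[(2E)-2-methylbut-2-enoyl]oxy}-2-(2-oxoethyl)-2,3-dihydro-1-benzofuran-5-yl]ethyl (2E)-2-methylbut-2-enoate | O=CC[C@H]1Oc2ccc([C@@H](C)OC(=O)/C(C)=C/C)cc2[C@@H]1OC(=O)/C(C)=C/C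
F5 | step 6 | (1R)-1-[(2R,3S)-2-[1-(dimethylamino)-3-oxopropan-2-yl]-3-{[(2E)-2-methylbut-2-enoyl]oxy}-2,3-dihydro-1-benzofuran-5-yl]ethyl (2E)-2-methylbut-2-enoate | CN(C)CC(C=O)[C@H]1Oc2ccc([C@@H](C)OC(=O)/C(C)=C/C)cc2[C@@H]1OC(=O)/C(C)=C/C
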